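**Plan**

- Retrosynthesis: the enol acetate and the two phenol silyl groups are removed first. Then both C=C bonds of the quinone ring are cut: the one between the acetoxy-bearing carbon and its aryl-bearing neighbour, and the one between the ring CH and its aryl-bearing neighbour.
- Enabling feature: the quinone ring is two head-to-tail Ar–C–C(=O)–C units. In each, the aryl-bearing ring carbon is benzylic and next to a ring carbonyl (a donor). The far carbon (C–OAc in one unit, C–H in the other) is a carboxyl-level or aldehyde-level acceptor. An arylpyruvic acid plus an arylpyruvaldehyde, minus alcohol and water, is therefore already at the hydroxyquinone oxidation level. This copies the presumed biosynthetic dimerization of 4-hydroxyphenylpyruvate to terphenylquinones.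
- Precursors: the acid half is used as its enol acetonide, a 5-arylidene-1,3-dioxolan-4-one. This temporary ring activates the carboxyl, masks the ketone and releases an enolate on acylation. The aldehyde half is a benzyl ketone with the aldehyde carbon held as a diethyl acetal.
- Forward: one silylated 4-hydroxybenzaldehyde feeds both halves. The key step builds the only new ring (the quinone) in one flask. O-acetylation and desilylation finish the route.
- Stereochemistry: the target has no stereocentre. The only stereo element on the way, the Z alkene of the dioxolanone, is erased in the key step.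

Key step: step 6

Remark: the hydroxyquinone and its acetate are written as 1,4-benzoquinone tautomers, which are taken to be the stable forms.

**Route**

Step 1
Reactants: 1 4-hydroxybenzaldehyde
Product: 2 4-(triisopropylsilyloxy)benzaldehyde
Conditions: i-Pr3SiCl, imidazole, DMF, rt
Reagents that add atoms: triisopropylsilyl chloride, CC(C)[Si](Cl)(C(C)C)C(C)C
Why: Standard phenol silylation; the aryl triisopropylsilyl ether should tolerate enolates, the Grignard reagent and aqueous acid, and is cleaved by fluoride at the end.

Step 2
Reactants: 2 4-(triisopropylsilyloxy)benzaldehyde; 3 2,2-dimethyl-1,3-dioxolan-4-one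
Product: 6 (Z)-2,2-dimethyl-5-[4-(triisopropylsilyloxy)benzylidene]-1,3-dioxolan-4-one, via aldol adduct 4 (not isolated), via mesylate 5 (not isolated)
Conditions: 3, LiN(SiMe3)2, THF, −78 °C; then 2; then MsCl, −78 → 0 °C; then DBU, rt
Reagents that add atoms: none
Why: Aldol addition of the lithium enolate of the glycolic acid acetonide to a non-enolizable aldehyde, O-mesylation and E1cB elimination (aldol condensation) should give the conjugated Z alkene, whose geometry is of no consequence later.

Step 3
Reactants: 2 4-(triisopropylsilyloxy)benzaldehyde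
Product: 7 [4-(triisopropylsilyloxy)phenyl]methanol
Conditions: NaBH4, MeOH, 0 °C
Reagents that add atoms: none
Why: Routine hydride reduction of an aromatic aldehyde, to which the aryl silyl ether is inert.

Step 4
Reactants: 7 [4-(triisopropylsilyloxy)phenyl]methanol
Product: 8 4-(triisopropylsilyloxy)benzyl chloride
Conditions: SOCl2, cat. DMF, CH2Cl2, 0 °C
Reagents that add atoms: thionyl chloride, O=S(Cl)Cl
Why: Chlorodehydroxylation through the chlorosulfite is fast for an electron-rich benzylic alcohol at low temperature; the chloride is used at once.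

Step 5
Reactants: 8 4-(triisopropylsilyloxy)benzyl chloride; 9 ethyl diethoxyacetate
Product: 11 1,1-diethoxy-3-[4-(triisopropylsilyloxy)phenyl]propan-2-one, via Grignard reagent 10 (not isolated)
Conditions: Mg, THF, 0 °C → rt (slow addition, dilute); then added to 9, THF, −78 °C; aq NH4Cl
Reagents that add atoms: none
Why: Grignard acylation of an α,α-dialkoxy ester should stop at the ketone, because the magnesium hemiketal is held by chelation to the α-alkoxy groups at −78 °C and collapses only on work-up.

Step 6
Reactants: 11 1,1-diethoxy-3-[4-(triisopropylsilyloxy)phenyl]propan-2-one; 6 (Z)-2,2-dimethyl-5-[4-(triisopropylsilyloxy)benzylidene]-1,3-dioxolan-4-one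
Product: 13 2-hydroxy-3,6-bis[4-(triisopropylsilyloxy)phenyl]-1,4-benzoquinone, via triketone acetal 12 (not isolated)
Conditions: 11, LiN(SiMe3)2 (2.1 equiv), THF, −78 °C; then 6 (1.15 equiv), −78 → 0 °C; then 4 M aq HCl, rt → 40 °C, same flask
Reagents that add atoms: none
Why: Proposed new method: the benzylic lithium enolate of 11 should attack the lactone carbonyl of 6 (Claisen acylation, first new C–C bond), the tetrahedral intermediate collapses with opening of the acetonide and loss of acetone, and the freed 1,2-diketone enolate is carried as the dianion of triketone acetal 12; acidification then ionizes the acetal (to the oxocarbenium ion or the free aldehyde), the enol carbon of the arylpyruvoyl end attacks it (second new C–C bond), and loss of ethanol or water followed by enolization gives the hydroxyquinone with no change of oxidation level. The closest known reaction types are the acylation of ester enolates by 5-alkylidene-1,3-dioxolan-4-ones, the base-induced self-condensation of butane-2,3-dione to 2,5-dimethyl-1,4-benzoquinone, and in nature the head-to-tail double Claisen dimerization of 4-hydroxyphenylpyruvate to atromentin; the crossed ketoacid/ketoaldehyde version in one flask is untested. The six-membered carbocycle closes in the second event by a 6-(enolendo)-exo-trig aldol-type attack and becomes irreversible on elimination to the quinone. No stereocentre is formed. Cross- over self-condensation is secured because 6 has no acidic hydrogen and no free ketone, while 11 has a single enolizable (benzylic) position and keeps its aldehyde carbon masked until the acid is added. In the closure the competing aldol onto the ring ketone would be a disfavoured 5-(enolendo)-exo-trig process and oxygen-centred cyclizations to hemiketals are reversible, so the quinone should be the sink.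

Step 7
Reactants: 13 2-hydroxy-3,6-bis[4-(triisopropylsilyloxy)phenyl]-1,4-benzoquinone
Product: 14 3,6-dioxo-2,5-bis[4-(triisopropylsilyloxy)phenyl]cyclohexa-1,4-dien-1-yl acetate
Conditions: Ac2O, i-Pr2NEt, CH2Cl2, 0 °C
Reagents that add atoms: acetic anhydride, CC(=O)OC(C)=O
Why: O-acylation of the vinylogous carboxylate of a hydroxyquinone with a non-nucleophilic base should give the acetoxy-1,4-quinone, the more stable of the two possible O-acyl isomers.

Step 8
Reactants: 14 3,6-dioxo-2,5-bis[4-(triisopropylsilyloxy)phenyl]cyclohexa-1,4-dien-1-yl acetate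
Product: 15 neonambiquinone A (2,5-bis(4-hydroxyphenyl)-3,6-dioxocyclohexa-1,4-dien-1-yl acetate)
Conditions: HF·pyridine, THF, 0 °C → rt (polypropylene vessel)
Reagents that add atoms: none
Why: Fluoride-assisted cleavage of aryl silyl ethers under acidic, non-nucleophilic conditions should spare the enol acetate, a vinylogous anhydride that would not survive basic fluoride or hydrogenolysis.

**Compound list**

1 | 4-hydroxybenzaldehyde | O=Cc1ccc(O)cc1 | starting material
2 | 4-(triisopropylsilyloxy)benzaldehyde | O=Cc1ccc(O[Si](C(C)C)(C(C)C)C(C)C)cc1 | intermediate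
3 | 2,2-dimethyl-1,3-dioxolan-4-one | CC1(C)OCC(=O)O1 | starting material
4 | 5-{hydroxy[4-(triisopropylsilyloxy)phenyl]methyl}-2,2-dimethyl-1,3-dioxolan-4-one (aldol adduct, racemic diastereomer mixture, formed as lithium alkoxide) | CC1(C)OC(C(O)c2ccc(O[Si](C(C)C)(C(C)C)C(C)C)cc2)C(=O)O1 | intermediate (not isolated)
5 | methanesulfonate of 4 (racemic diastereomer mixture) | CC1(C)OC(C(OS(C)(=O)=O)c2ccc(O[Si](C(C)C)(C(C)C)C(C)C)cc2)C(=O)O1 | intermediate (not isolated)
6 | (Z)-2,2-dimethyl-5-[4-(triisopropylsilyloxy)benzylidene]-1,3-dioxolan-4-one | CC1(C)OC(=O)/C(=C/c2ccc(O[Si](C(C)C)(C(C)C)C(C)C)cc2)O1 | intermediate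
7 | [4-(triisopropylsilyloxy)phenyl]methanol | OCc1ccc(O[Si](C(C)C)(C(C)C)C(C)C)cc1 | intermediate
8 | 4-(triisopropylsilyloxy)benzyl chloride | ClCc1ccc(O[Si](C(C)C)(C(C)C)C(C)C)cc1 | intermediate
9 | ethyl diethoxyacetate | CCOC(=O)C(OCC)OCC | starting material
10 | 4-(triisopropylsilyloxy)benzylmagnesium chloride | Cl[Mg]Cc1ccc(O[Si](C(C)C)(C(C)C)C(C)C)cc1 | intermediate (not isolated)
11 | 1,1-diethoxy-3-[4-(triisopropylsilyloxy)phenyl]propan-2-one | CCOC(OCC)C(=O)Cc1ccc(O[Si](C(C)C)(C(C)C)C(C)C)cc1 | intermediate
12 | 1,1-diethoxy-3,6-bis[4-(triisopropylsilyloxy)phenyl]hexane-2,4,5-trione (drawn as the keto form; present as its lithium enolate, racemic) | CCOC(OCC)C(=O)C(c1ccc(O[Si](C(C)C)(C(C)C)C(C)C)cc1)C(=O)C(=O)Cc1ccc(O[Si](C(C)C)(C(C)C)C(C)C)cc1 | intermediate (not isolated)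
13 | 2-hydroxy-3,6-bis[4-(triisopropylsilyloxy)phenyl]-1,4-benzoquinone | OC1=C(c2ccc(O[Si](C(C)C)(C(C)C)C(C)C)cc2)C(=O)C=C(c2ccc(O[Si](C(C)C)(C(C)C)C(C)C)cc2)C1=O | intermediate
14 | 3,6-dioxo-2,5-bis[4-(triisopropylsilyloxy)phenyl]cyclohexa-1,4-dien-1-yl acetate | CC(=O)OC1=C(c2ccc(O[Si](C(C)C)(C(C)C)C(C)C)cc2)C(=O)C=C(c2ccc(O[Si](C(C)C)(C(C)C)C(C)C)cc2)C1=O | intermediate
15 | neonambiquinone A | CC(=O)OC1=C(c2ccc(O)cc2)C(=O)C=C(c2ccc(O)cc2)C1=O | target

**Summary**

Total step count: 8. Longest linear sequence: 7 steps (steps 1, 3, 4, 5, 6, 7, 8).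

**Steps most likely to fail**

1. Step 6 (proposed new method). The acylation may go through the enolate oxygen instead of carbon, or stall by proton transfer from the acidic acylation product. In the acid stage the α-keto acetal may ionize slowly, the open-chain intermediate may be diverted by cyclodehydration through oxygen to a furanone, and the silyl ethers may be partly lost.
Fallback (known chemistry only; sets out from 2, returns at 13): Baeyer–Villiger oxidation of 2 (3-chloroperbenzoic acid, CH2Cl2) should give 4-(triisopropylsilyloxy)phenyl formate F1. Its methanolysis (Et3N, MeOH) should give 4-(triisopropylsilyloxy)phenol F2. Triflation (Tf2O, pyridine) should give 4-(triisopropylsilyloxy)phenyl trifluoromethanesulfonate F3. Twofold Suzuki–Miyaura coupling of F3 with purchasable 2,5-dimethoxy-1,4-phenylenediboronic acid (Pd(PPh3)4, K3PO4, dioxane, 90 °C) should give 1,4-dimethoxy-2,5-bis[4-(triisopropylsilyloxy)phenyl]benzene F4. Oxidative demethylation ((NH4)2Ce(NO3)6, MeCN–H2O, 0 °C) should give 2,5-bis[4-(triisopropylsilyloxy)phenyl]-1,4-benzoquinone F5. Nucleophilic mono-epoxidation (t-BuOOH, DBU, CH2Cl2) should give 1,4-bis[4-(triisopropylsilyloxy)phenyl]-7-oxabicyclo[4.1.0]hept-3-ene-2,5-dione F6. Acid-induced epoxide opening and enolization (BF3·OEt2, CH2Cl2), the classical conversion of a quinone epoxide into a hydroxyquinone, should then give 13.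

2. Step 8. The acetyl group may be lost or may migrate during desilylation, by hydrolysis of the vinylogous anhydride or by intermolecular transfer to the freed phenols.
Fallback (sets out from 13, returns at 15): the order of the last two operations is reversed. Desilylation of 13 (Et3N·3HF, THF) should give 2-hydroxy-3,6-bis(4-hydroxyphenyl)-1,4-benzoquinone F7. Selectivity would then rest on acidity instead of protection: one equivalent of NaHCO3 should ionize only the hydroxyquinone (pKa about 3–4) and not the phenols (pKa about 10), and one equivalent of acetyl chloride in acetone at −20 °C should acetylate that anion to give 15.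

3. Step 5. Homocoupling may compete while the electron-rich benzylic Grignard reagent forms, and a second addition to the ester may occur.
Fallback (sets out from 6, returns at 11): both halves would then come from the same dioxolanone. Reduction of 6 (i-Bu2AlH, CH2Cl2, −78 °C) should give the lactol (Z)-2,2-dimethyl-5-[4-(triisopropylsilyloxy)benzylidene]-1,3-dioxolan-4-ol F8. Acid-catalysed ethanolysis (EtOH, cat. camphorsulfonic acid, 3 Å molecular sieves) should open the acetonide, acetalize the aldehyde carbon and let the enol revert to the ketone, giving 11.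

**Further compounds**

F1 | step 6 | 4-(triisopropylsilyloxy)phenyl formate | O=COc1ccc(O[Si](C(C)C)(C(C)C)C(C)C)cc1
F2 | step 6 | 4-(triisopropylsilyloxy)phenol | Oc1ccc(O[Si](C(C)C)(C(C)C)C(C)C)cc1
F3 | step 6 | 4-(triisopropylsilyloxy)phenyl trifluoromethanesulfonate | O=S(=O)(Oc1ccc(O[Si](C(C)C)(C(C)C)C(C)C)cc1)C(F)(F)F
F4 | step 6 | 1,4-dimethoxy-2,5-bis[4-(triisopropylsilyloxy)phenyl]benzene | COc1cc(-c2ccc(O[Si](C(C)C)(C(C)C)C(C)C)cc2)c(OC)cc1-c1ccc(O[Si](C(C)C)(C(C)C)C(C)C)cc1
F5 | step 6 | 2,5-bis[4-(triisopropylsilyloxy)phenyl]-1,4-benzoquinone | O=C1C=C(c2ccc(O[Si](C(C)C)(C(C)C)C(C)C)cc2)C(=O)C=C1c1ccc(O[Si](C(C)C)(C(C)C)C(C)C)cc1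
F6 | step 6 | 1,4-bis[4-(triisopropylsilyloxy)phenyl]-7-oxabicyclo[4.1.0]hept-3-ene-2,5-dione (racemic) | O=C1C=C(c2ccc(O[Si](C(C)C)(C(C)C)C(C)C)cc2)C(=O)C2OC12c1ccc(O[Si](C(C)C)(C(C)C)C(C)C)cc1
F7 | step 8 | 2-hydroxy-3,6-bis(4-hydroxyphenyl)-1,4-benzoquinone | OC1=C(c2ccc(O)cc2)C(=O)C=C(c2ccc(O)cc2)C1=O
F8 | step 5 | (Z)-2,2-dimethyl-5-[4-(triisopropylsilyloxy)benzylidene]-1,3-dioxolan-4-ol (racemic) | CC1(C)OC(O)/C(=C/c2ccc(O[Si](C(C)C)(C(C)C)C(C)C)cc2)O1
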